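## Retrosynthetic overview

1. Selaginellin A ⇐ a tris(methyl ether) triaryl carbinol (global BBr3 demethylation with loss of water) ⇐ a diaryl ketone + PhLi ⇐ a bromo chloro diaryl ketone, by Sonogashira (alkyne arm) and Suzuki (biaryl arm) couplings.
2. The bromo chloro ketone ⇐ a 5-aroyl-2-pyrone + 1,1-dimethoxyethene. An inverse-electron-demand Diels–Alder / retro-Diels–Alder (loss of CO2) / methanol-elimination cascade builds the oxygenated six-membered ring (ring D, the later dienone; C-1' bears the exocyclic carbon, C-4' the oxygen) by forming C-2'–C-3' and C-4'–C-5'.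
3. Enabling feature: ring D is the dehydrated form of a 4-hydroxyphenyl carbinol, a ring of four CH groups with the exocyclic carbon at C-1' and the oxygen at C-4' (para). C-2', C-1', C-6', C-5' map onto C-6, C-5, C-4, C-3 of a 2-pyrone and C-3'/C-4' onto a ketene CH–C(=O) unit. The exocyclic carbon, held at the ketone level, is the C-5 acceptor that makes the pyrone an electron-poor diene and sends the oxygenated carbon para to it.
4. The 5-aroyl-2-pyrone ⇐ coumaloyl chloride (from coumalic acid) + the arylzinc made from 2-bromo-4-chlorotoluene by lithiation between the two halogens. The carboxyl carbon of coumalic acid becomes the exocyclic carbon of the quinone methide.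
5. Order of rings: ring A (central benzene) is bought; ring D is formed in step 3; the two anisyl rings are attached in steps 4 and 5 and the phenyl ring in step 6; the ketone returns to the alkene level in step 7.

Key step: step 3

Remark: the target has no stereocentre; the stereocentres met on the way (bridgeheads of 8, carbinol carbon of 16, 17 and 18) are racemic and are erased.

## Route

Step 1
Reactants: 1 coumalic acid (2-oxo-2H-pyran-5-carboxylic acid)
Product: 2 coumaloyl chloride (2-oxo-2H-pyran-5-carbonyl chloride)
Conditions: (COCl)2, cat. DMF, CH2Cl2, 0 to 25 °C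
Reagents that add atoms: oxalyl chloride, ClC(=O)C(=O)Cl
Why: Acid chloride formation through the Vilsmeier-type chloroiminium catalyst should proceed cleanly because the 2-pyrone ring tolerates HCl and no nucleophile is present that could attack C-6.

Step 2
Reactants: 3 2-bromo-4-chlorotoluene; 2 coumaloyl chloride
Product: 6 (2-bromo-6-chloro-3-methylphenyl)(6-oxo-6H-pyran-3-yl)methanone, via aryllithium 4 (not isolated), via arylzinc chloride 5 (not isolated)
Conditions: lithium 2,2,6,6-tetramethylpiperidide (from 2,2,6,6-tetramethylpiperidine and n-BuLi), THF, −78 °C; ZnCl2, −78 to 0 °C; then 2, Pd(PPh3)4 (5 mol%), 0 to 25 °C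
Reagents that add atoms: none
Why: Directed ortho-lithiation should occur at the C–H flanked by bromine and chlorine (the most acidic ring position), transmetalation to zinc at −78 °C forestalls loss of LiBr to an aryne, and the Negishi acylation (zerovalent palladium inserts into the acyl C–Cl bond far faster than into the hindered aryl bromide) should join the arylzinc to 2 without touching the lactone, the hindered amine by-product being too bulky to be acylated.

Step 3
Reactants: 6 (2-bromo-6-chloro-3-methylphenyl)(6-oxo-6H-pyran-3-yl)methanone; 7 1,1-dimethoxyethene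
Product: 10 (2-bromo-6-chloro-3-methylphenyl)(4-methoxyphenyl)methanone, via bridged lactone 8 (not isolated), via diene ketal 9 (not isolated)
Conditions: 7 (4 equiv), PhMe, sealed tube, 110 °C
Reagents that add atoms: none
Why: The electron-poor 2-pyrone diene of 6 (C-3 to C-6) and the electron-rich alkene of 7 should combine in an inverse-electron-demand Diels–Alder reaction to the bridged lactone 8, which expels CO2 by retro-[4+2] to the diene ketal 9 and then loses methanol by 1,2-elimination, aromatisation being the driving force. The closest known reaction type is the conversion of coumalate esters (5-alkoxycarbonyl-2-pyrones) and other acceptor-substituted 2-pyrones into alkoxyarenes with ketene acetals, of which 6 is the ketone analogue. The new six-membered carbocycle is closed by an intermolecular [4+2] cycloaddition in which both bonds form in one, probably asynchronous, event led by the CH2-to-C-6 bond; the two bridgehead stereocentres of 8 are transient and vanish in 10, so no stereocontrol is required. The selectivity that matters is regiochemical: the aroyl group at C-5 makes C-6 (β to the ketone and bonded to the ring oxygen) the most electrophilic diene terminus, so the nucleophilic CH2 carbon of 7 bonds to C-6 and the acetal carbon to C-3, which places the methoxy group para to the carbon that bears the ketone. Addition of 7 across the aroyl enone (hetero-Diels–Alder) would give an ortho-ester-type adduct that can revert at 110 °C, whereas the carbocyclic adduct is drained irreversibly by CO2 loss, and the aryl bromide, the aryl chloride and the hindered ketone are inert under these neutral thermal conditions.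

Step 4
Reactants: 10 (2-bromo-6-chloro-3-methylphenyl)(4-methoxyphenyl)methanone; 11 4-ethynylanisole (1-ethynyl-4-methoxybenzene)
Product: 12 {6-chloro-2-[(4-methoxyphenyl)ethynyl]-3-methylphenyl}(4-methoxyphenyl)methanone
Conditions: PdCl2(PhCN)2 (3 mol%), P(t-Bu)3 (6 mol%), CuI (2 mol%), i-Pr2NH, dioxane, 25 to 45 °C
Reagents that add atoms: none
Why: In this Sonogashira coupling the bulky, electron-rich phosphine should allow oxidative addition to the doubly ortho-substituted C–Br bond near room temperature, where the aryl chloride does not react, so only the bromide is alkynylated.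

Step 5
Reactants: 12 {6-chloro-2-[(4-methoxyphenyl)ethynyl]-3-methylphenyl}(4-methoxyphenyl)methanone; 13 4-methoxyphenylboronic acid
Product: 14 {4'-methoxy-3-[(4-methoxyphenyl)ethynyl]-4-methyl-[1,1'-biphenyl]-2-yl}(4-methoxyphenyl)methanone
Conditions: Pd(OAc)2 (3 mol%), SPhos (6 mol%), K3PO4, PhMe/H2O, 100 °C
Reagents that add atoms: none
Why: Suzuki–Miyaura coupling with a dialkylbiarylphosphine ligand should engage the aryl chloride, which is activated by the ortho ketone, while the diaryl alkyne, the ketone and the methyl ethers are inert to the mild base.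

Step 6
Reactants: 14 {4'-methoxy-3-[(4-methoxyphenyl)ethynyl]-4-methyl-[1,1'-biphenyl]-2-yl}(4-methoxyphenyl)methanone; 15 phenyllithium
Product: 17 {4'-methoxy-3-[(4-methoxyphenyl)ethynyl]-4-methyl-[1,1'-biphenyl]-2-yl}(4-methoxyphenyl)(phenyl)methanol (racemic), via lithium alkoxide 16 (not isolated)
Conditions: PhLi (2 equiv), THF, −78 to 0 °C; then H2O
Reagents that add atoms: none
Why: 1,2-Addition of the small aryllithium to a non-enolisable diaryl ketone should be clean at low temperature, where neither carbolithiation of the alkyne nor alkoxide addition to it competes; the new carbinol stereocentre forms as a racemate and is erased in step 7.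

Step 7
Reactants: 17 {4'-methoxy-3-[(4-methoxyphenyl)ethynyl]-4-methyl-[1,1'-biphenyl]-2-yl}(4-methoxyphenyl)(phenyl)methanol
Product: 19 selaginellin A, via triphenolic carbinol 18 (not isolated)
Conditions: BBr3 (6 equiv), CH2Cl2, −78 to 0 °C; then H2O, 25 °C
Reagents that add atoms: none
Why: BBr3 should cleave the three aryl methyl ethers (Lewis acid-assisted SN2 attack of bromide on the methyl groups) and, on aqueous work-up, the (4-hydroxyphenyl)carbinol level 18 loses water spontaneously to the extended quinone methide, the conjugated fuchsone being the thermodynamic sink and the carbinol stereocentre disappearing with it.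

## Compound list

1 | coumalic acid (2-oxo-2H-pyran-5-carboxylic acid) | OC(=O)C1=COC(=O)C=C1 | starting material
2 | coumaloyl chloride (2-oxo-2H-pyran-5-carbonyl chloride) | ClC(=O)C1=COC(=O)C=C1 | intermediate
3 | 2-bromo-4-chlorotoluene | Cc1ccc(Cl)cc1Br | starting material
4 | (2-bromo-6-chloro-3-methylphenyl)lithium | Cc1ccc(Cl)c([Li])c1Br | intermediate
5 | (2-bromo-6-chloro-3-methylphenyl)zinc chloride | Cc1ccc(Cl)c([Zn]Cl)c1Br | intermediate
6 | (2-bromo-6-chloro-3-methylphenyl)(6-oxo-6H-pyran-3-yl)methanone | Cc1ccc(Cl)c(C(=O)C2=COC(=O)C=C2)c1Br | intermediate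
7 | 1,1-dimethoxyethene | COC(=C)OC | starting material
8 | 7-(2-bromo-6-chloro-3-methylbenzoyl)-5,5-dimethoxy-2-oxabicyclo[2.2.2]oct-7-en-3-one (racemic, bridgeheads fixed by the bicycle) | COC1(OC)CC2OC(=O)C1C=C2C(=O)c1c(Cl)ccc(C)c1Br | intermediate
9 | (2-bromo-6-chloro-3-methylphenyl)(4,4-dimethoxycyclohexa-1,5-dien-1-yl)methanone | COC1(OC)CC=C(C=C1)C(=O)c1c(Cl)ccc(C)c1Br | intermediate
10 | (2-bromo-6-chloro-3-methylphenyl)(4-methoxyphenyl)methanone | COc1ccc(cc1)C(=O)c1c(Cl)ccc(C)c1Br | intermediate
11 | 4-ethynylanisole (1-ethynyl-4-methoxybenzene) | COc1ccc(cc1)C#C | starting material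
12 | {6-chloro-2-[(4-methoxyphenyl)ethynyl]-3-methylphenyl}(4-methoxyphenyl)methanone | COc1ccc(cc1)C(=O)c1c(Cl)ccc(C)c1C#Cc1ccc(OC)cc1 | intermediate
13 | 4-methoxyphenylboronic acid | COc1ccc(cc1)B(O)O | starting material
14 | {4'-methoxy-3-[(4-methoxyphenyl)ethynyl]-4-methyl-[1,1'-biphenyl]-2-yl}(4-methoxyphenyl)methanone | COc1ccc(cc1)C(=O)c1c(-c2ccc(OC)cc2)ccc(C)c1C#Cc1ccc(OC)cc1 | intermediate
15 | phenyllithium | [Li]c1ccccc1 | starting material
16 | lithium alkoxide of 17 (racemic) | COc1ccc(cc1)C(O[Li])(c1ccccc1)c1c(-c2ccc(OC)cc2)ccc(C)c1C#Cc1ccc(OC)cc1 | intermediate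
17 | {4'-methoxy-3-[(4-methoxyphenyl)ethynyl]-4-methyl-[1,1'-biphenyl]-2-yl}(4-methoxyphenyl)(phenyl)methanol (racemic) | COc1ccc(cc1)C(O)(c1ccccc1)c1c(-c2ccc(OC)cc2)ccc(C)c1C#Cc1ccc(OC)cc1 | intermediate
18 | 4-[hydroxy{4'-hydroxy-3-[(4-hydroxyphenyl)ethynyl]-4-methyl-[1,1'-biphenyl]-2-yl}(phenyl)methyl]phenol (racemic) | Oc1ccc(cc1)C(O)(c1ccccc1)c1c(-c2ccc(O)cc2)ccc(C)c1C#Cc1ccc(O)cc1 | intermediate
19 | selaginellin A, 4-[{4'-hydroxy-3-[(4-hydroxyphenyl)ethynyl]-4-methyl-[1,1'-biphenyl]-2-yl}(phenyl)methylidene]cyclohexa-2,5-dien-1-one | Cc1ccc(-c2ccc(O)cc2)c(C(=C2C=CC(=O)C=C2)c2ccccc2)c1C#Cc1ccc(O)cc1 | target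

## Step count and risks

Total: 7 steps. Longest linear sequence: 7 steps from coumalic acid 1 (6 steps from 2-bromo-4-chlorotoluene 3).

Steps most likely to fail:

1. **Step 3.** The cascade may stall before aromatisation (slow CO2 extrusion or slow loss of methanol), or the ketene acetal may be used up by addition across the aroyl enone or by open-chain Michael addition at C-6 and oligomerisation. Fallback, setting out from 6 and coming back at 10: 6 is heated with ethoxyethyne (PhMe, sealed tube, 90 °C). With an alkyne as the two-carbon partner the cycloadduct aromatises by CO2 loss alone, with no elimination step, and the same polarisation of the pyrone should give (2-bromo-6-chloro-3-methylphenyl)(4-ethoxyphenyl)methanone F1. BBr3 (CH2Cl2, 0 °C) cleaves the ethyl ether to (2-bromo-6-chloro-3-methylphenyl)(4-hydroxyphenyl)methanone F2, and MeI/K2CO3 (acetone, 50 °C) returns to 10.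

2. **Step 2.** Loss of LiBr from the ortho-bromo aryllithium (aryne formation) before transmetalation, or conjugate attack of the organometallic on C-6 of the pyrone in place of acylation. Fallback with reversed polarity, setting out from 3 and coming back at 6: 3 is lithiated (LDA, THF, −78 °C) and quenched with CO2 to give 2-bromo-6-chloro-3-methylbenzoic acid F3. (COCl)2/cat. DMF converts it into 2-bromo-6-chloro-3-methylbenzoyl chloride F4. Stille acylation (Pd2(dba)3, tri(2-furyl)phosphine, PhMe, 80 °C) with 5-(trimethylstannyl)-2H-pyran-2-one F5 (from purchased 5-bromo-2H-pyran-2-one, hexamethylditin, Pd(PPh3)4, dioxane, 100 °C) should deliver 6 under neutral conditions.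

3. **Step 7.** Ionisation of the carbinol by the Lewis acid followed by Friedel–Crafts ring closure onto the neighbouring anisyl ring (fluorene formation), or bromoboration of the alkyne during the slow cleavage of three ethers. Fallback that keeps acid away from the carbinol, setting out from 14 and coming back at 18: the three methyl ethers are cleaved at the ketone stage with EtSNa (DMF, 120 °C) to {4'-hydroxy-3-[(4-hydroxyphenyl)ethynyl]-4-methyl-[1,1'-biphenyl]-2-yl}(4-hydroxyphenyl)methanone F6. TBSCl/imidazole (DMF, 25 °C) gives the tris(tert-butyldimethylsilyl) ether of that ketone F7. PhLi (THF, −78 °C) gives the tris(tert-butyldimethylsilyl) ether of the triphenolic carbinol F8. TBAF/AcOH (THF, 0 °C) frees 18, which on brief contact with dilute HCl dehydrates to 19 as in step 7.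

Further compounds
F1 | step 3 | (2-bromo-6-chloro-3-methylphenyl)(4-ethoxyphenyl)methanone | CCOc1ccc(cc1)C(=O)c1c(Cl)ccc(C)c1Br
F2 | step 3 | (2-bromo-6-chloro-3-methylphenyl)(4-hydroxyphenyl)methanone | Oc1ccc(cc1)C(=O)c1c(Cl)ccc(C)c1Br
F3 | step 2 | 2-bromo-6-chloro-3-methylbenzoic acid | OC(=O)c1c(Cl)ccc(C)c1Br
F4 | step 2 | 2-bromo-6-chloro-3-methylbenzoyl chloride | ClC(=O)c1c(Cl)ccc(C)c1Br
F5 | step 2 | 5-(trimethylstannyl)-2H-pyran-2-one | C[Sn](C)(C)C1=COC(=O)C=C1
F6 | step 7 | {4'-hydroxy-3-[(4-hydroxyphenyl)ethynyl]-4-methyl-[1,1'-biphenyl]-2-yl}(4-hydroxyphenyl)methanone | Oc1ccc(cc1)C(=O)c1c(-c2ccc(O)cc2)ccc(C)c1C#Cc1ccc(O)cc1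
F7 | step 7 | tris(tert-butyldimethylsilyl) ether of F6 | CC(C)(C)[Si](C)(C)Oc1ccc(cc1)C(=O)c1c(-c2ccc(O[Si](C)(C)C(C)(C)C)cc2)ccc(C)c1C#Cc1ccc(O[Si](C)(C)C(C)(C)C)cc1
F8 | step 7 | tris(tert-butyldimethylsilyl) ether of carbinol 18 (racemic) | CC(C)(C)[Si](C)(C)Oc1ccc(cc1)C(O)(c1ccccc1)c1c(-c2ccc(O[Si](C)(C)C(C)(C)C)cc2)ccc(C)c1C#Cc1ccc(O[Si](C)(C)C(C)(C)C)cc1
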